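## The problem

Target 20 is a (2S)-flavanone. Ring A carries a free hydroxyl at C5 and a methyl ether at C7, and ring C holds the only stereocentre, C2. Ring B is a contiguously 1',2',3',4'-tetrasubstituted benzene with a geranyl chain at C2', a free hydroxyl at C3' and a methyl ether at C4'. The hardest part of the skeleton is ring B: the C10 chain sits at the most crowded position, between C1' and the C3' oxygen, and its C2''=C3'' double bond must be E. No other stereocentre exists to control C2, so its configuration has to come from a catalyst. C2 is also benzylic and β to the ketone, so it can be lost by retro-oxa-Michael opening to the chalcone; it should therefore be set late and kept away from strong base afterwards. The groups that will not survive rough treatment are the geranyl diene (under acid the C3' hydroxyl can add to C3'' to give a chroman) and the β-aryloxy ketone. The two phenols must also be kept distinct from the two methyl ethers, which is best done by buying both methyl ethers already in place. The feature that opens the key step is twofold: C2' lies between two groups that can both direct metalation (a masked C1' aldehyde and an acetal-type ether on the C3' oxygen), and the C2''=C3'' alkene lies exactly one carbon (C1'') from ring B. The C1''–C2'' bond is therefore a benzyl–alkenyl bond, and it can be made by coupling a C2' benzylic halide with an alkenyl metal whose geometry and C3'' methyl group come from syn-carbometalation of a terminal alkyne.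

## Retrosynthesis

**20 to 19 (two O–CH2OMe bonds).** Both phenols are carried as methoxymethyl ethers and released together in the last step. On ring B this ether is what directs lithiation to C2', and it survives organolithium, hydride, organoaluminium and hydroxide. A benzyl ether would need hydrogenolysis, which the diene excludes, and a silyl ether would not survive the lithiation or the hydroxide. The forward step has to cleave two acetal ethers with acid mild enough to spare the diene and C2.

**19 to 18 (O1–C2).** Opening ring C at the aryl ether bond removes the only stereocentre and gives the achiral 2'-hydroxychalcone 18. Cutting C2–C1' instead would require conjugate addition of an ortho-substituted aryl metal that already carries the chain to a chromone, which is a poor match for that chemistry. The forward reaction must be a catalyst-controlled, enantioselective 6-endo oxa-Michael addition.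

**18 to 15 and 17 (the enone C=C, C2–C3 of the flavanone).** An aldol condensation divides the molecule into two arenes of similar size: the ring B aldehyde 15 and the ring A ketone 17. Ketone 17 comes in one step from the commercially available, symmetric dihydroxy ketone 16, whose 4-methyl ether is already in place. The forward reaction is a hydroxide-mediated condensation that both acetal ethers and the diene tolerate.

**15 to 14 (aldehyde unmasked).** The aldehyde is carried as the dioxolane 14. The acetal is needed because the organoaluminium reagent of the key step would add to a free aldehyde, and it also serves as the second directing group in the lithiation.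

**14 to 8 and 13; 13 to 11 and 12 (C1''–C2'' and C3''–CH3).** This is the key disconnection.
- Against direct allylation: attaching the intact C10 chain to a C2' aryl metal with a geranyl electrophile would face SN2/SN2' competition at a doubly ortho-substituted nucleophile and would inherit its geometry from the reagent.
- Against a Claisen route: rearrangement of a C3' O-geranyl ether would deliver the chain with allylic transposition.
- For the chosen cut: only a one-carbon unit is placed on the ring, and the E alkene is created by mechanism. The precursors are far simpler: the benzylic chloride 8, the C8 enyne 11 and trimethylaluminium 12.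
- Asked of the forward reaction: syn addition with methyl on the internal carbon, no reaction at the C6''=C7'' alkene, coupling at an sp3 benzylic carbon with retention at the alkenyl carbon, and tolerance of two acetals.

**8 to 6 to 3 to 2 to 1 (C–Cl, then C2'–C1'').** The chloride 8 comes from the benzylic alcohol 6. The C2'–C1'' bond of 6 is made by directed ortho-metalation of 3 to the aryllithium 4, formylation to 5 and reduction in the same flask. Electrophilic substitution of isovanillin 1 would not place a carbon at this position cleanly, whereas the two flanking directing groups of 3 should. Acetal 3 comes from 1 by etherification to 2 and acetalisation.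

**11 to 9 (ketone to alkyne).** The enyne 11 is the terminal alkyne corresponding to the bulk terpenoid ketone 9, reached through the enol phosphate 10. Ketone 9 already contains the C6''=C7'' alkene and the gem-dimethyl terminus. The forward sequence needs kinetic enolisation at the methyl group, O-phosphorylation and base-induced elimination.

## Roads not taken

**Alternative 1:** Ring B itself is cut at C2'–C3' and C1'–C6', back to 3-methoxyfuran A1 and the geranyl-bearing ynoate A2. A (4+2) cycloaddition joins the nucleophilic C2 of A1 to the β-carbon of A2, and the bridged adduct opens and aromatises to the benzoate A3, the furan oxygen becoming the C3' hydroxyl.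
- Merits: all four substituents of ring B are placed in one step, with regiochemistry set by the polarisation of both partners, and the phenol appears unprotected. The route to the ring B fragment would be shorter than the chosen one, and that advantage is real.
- Weak points: A2 is a skipped enyne whose doubly activated CH2 invites isomerisation under the heat or Lewis acid that a β-alkyl ynoate, a sluggish dienophile, would need. A1 is a volatile, acid-labile enol ether. The acid that opens the adduct meets a free C3' phenol next to the C2''=C3'' alkene, which is the arrangement that cyclises to a chroman. The E geometry is inherited rather than created, and A3 still has to be brought to the aldehyde oxidation level.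
- Comparison: against the shorter count, the chosen plan offers steps that are each secure, a point of attachment fixed by two directing groups, and an alkene geometry made under conditions free of protic or strong Lewis acid.

**Alternative 2:** Ring A is cut at C8–C8a, C5–C6, C7–C8 and C4a–C5, back to the (S)-diazoketone A4 (ring C as a 2-aryl-2,3-dihydropyran-4-one already carrying ring B) and methoxyacetylene A5. Irradiation triggers Wolff rearrangement, (2+2) cycloaddition with A5, four-electron ring opening and six-electron electrocyclisation, giving A6, the target with only the ring B phenol protected.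
- Merits: the 5-hydroxy-7-methoxy pattern arises regiospecifically with no ring A protecting group. C2 is set earlier by an asymmetric cycloaddition and is never formed by a reversible conjugate addition, so on configurational security this road is better than the chosen one.
- Weak points: A4 needs many steps (a dihydropyranone with an acyl handle at C6, then diazo installation). A5 is volatile and unstable. The photochemical step exposes an enone chromophore and the geranyl diene to light, where energy transfer could scramble the C2''=C3'' geometry or cause (2+2) cycloaddition. The route also still needs the geranylated ring B aldehyde, so it does not address the chain.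
- Comparison: against the better stereocontrol, the chosen plan offers three steps from aldehyde 15 to the target, no diazo or photochemistry, and the option of correcting enantiopurity at the flavanone stage.

**Alternative 3:** Ring C is cut at O1–C8a and C4–C4a, back to the (S)-β-hydroxy ester A7 and the silyl triflate A8 as aryne precursor. The caesium alkoxide of A7 adds to the aryne generated from A8 at the carbon remote from the flanking methoxy group, and the resulting aryl anion attacks the ester to give the 5,7-dimethoxyflavanone A9.
- Merits: the route is convergent. The stereocentre is made beforehand by a dependable carbonyl addition or reduction and its C–O bond is not touched in the ring closure, so there is no retro-Michael erosion. In that respect it is better than the chosen plan.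
- Weak points: the β-alkoxide of A7 can fragment by retro-aldol or eliminate to a cinnamate before it meets the aryne. Arynes undergo ene reactions with alkenes bearing allylic hydrogens, and the chain has two such alkenes. A9 carries a methyl ether at C5 that must then be cleaved selectively by a Lewis acid in the presence of the diene and three other ethers.
- Comparison: the length is similar. The chosen plan offers the correct C5/C7 differentiation from a purchased ketone and no reagent that is indiscriminate towards the chain.

Key step: step 6

Assumption: the thiourea built on 9-amino-9-deoxy-epi-quinidine is taken to close ring C to the 2S flavanone; if its sense of induction proves opposite, the epi-quinine-derived pseudoenantiomer is used with no other change.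

## Steps

Step 1
Reactants: 1 isovanillin (3-hydroxy-4-methoxybenzaldehyde)
Product: 2 4-methoxy-3-(methoxymethoxy)benzaldehyde
Conditions: MOMCl, i-Pr2NEt, CH2Cl2, 0 °C → rt
Reagents that add atoms: chloromethyl methyl ether (MOMCl), COCCl
Why: Williamson-type O-alkylation of the phenol by the reactive α-chloro ether under amine base; the aldehyde is inert to these conditions.

Step 2
Reactants: 2 4-methoxy-3-(methoxymethoxy)benzaldehyde
Product: 3 2-[4-methoxy-3-(methoxymethoxy)phenyl]-1,3-dioxolane
Conditions: HOCH2CH2OH, PPTS (cat.), benzene, reflux, Dean–Stark
Reagents that add atoms: ethylene glycol, OCCO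
Why: Acid-catalysed acetalisation driven by azeotropic removal of water; the weak acid PPTS is chosen so that the aryl MOM ether should not exchange.

Step 3
Reactants: 3 2-[4-methoxy-3-(methoxymethoxy)phenyl]-1,3-dioxolane
Product: 6 [6-(1,3-dioxolan-2-yl)-3-methoxy-2-(methoxymethoxy)phenyl]methanol, via aryllithium 4 (not isolated), via aldehyde 5 (not isolated)
Conditions: n-BuLi, THF, −20 → 0 °C; DMF, −78 → 0 °C; then MeOH, NaBH4, 0 °C
Reagents that add atoms: N,N-dimethylformamide, CN(C)C=O
Why: Directed ortho-metalation: the MOM ether and the dioxolane both coordinate lithium and acidify the C–H between them, so deprotonation should occur at that position; formylation of 4 and borohydride reduction of 5 in the same flask give the benzylic alcohol that carries C1''.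

Step 4
Reactants: 6 [6-(1,3-dioxolan-2-yl)-3-methoxy-2-(methoxymethoxy)phenyl]methanol
Product: 8 2-[2-(chloromethyl)-4-methoxy-3-(methoxymethoxy)phenyl]-1,3-dioxolane, via benzylic methanesulfonate 7 (not isolated)
Conditions: MsCl, Et3N, LiCl, THF, 0 °C → rt
Reagents that add atoms: lithium chloride, [Li+].[Cl-]; methanesulfonyl chloride, CS(=O)(=O)Cl
Why: Sulfonylation of the primary benzylic alcohol followed by SN2 displacement by chloride, under basic, non-ionising conditions that should leave both acetals intact.

Step 5
Reactants: 9 6-methylhept-5-en-2-one
Product: 11 6-methylhept-5-en-1-yne, via enol phosphate 10 (not isolated)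
Conditions: LiN(i-Pr)2 (1.05 equiv), THF, −78 °C; ClP(O)(OEt)2, −78 °C → rt; then LiN(i-Pr)2 (2.2 equiv), −78 °C → rt; H2O
Reagents that add atoms: none
Why: Methyl ketone to terminal alkyne conversion through the enol phosphate: kinetic deprotonation at the methyl group and O-phosphorylation give 10, from which further amide base eliminates diethyl phosphate; the trisubstituted alkene is not affected.

Step 6
Reactants: 11 6-methylhept-5-en-1-yne; 12 trimethylaluminium; 8 2-[2-(chloromethyl)-4-methoxy-3-(methoxymethoxy)phenyl]-1,3-dioxolane
Product: 14 2-{2-[(2E)-3,7-dimethylocta-2,6-dien-1-yl]-4-methoxy-3-(methoxymethoxy)phenyl}-1,3-dioxolane, via alkenylalane 13 (not isolated)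
Conditions: 11, Me3Al (2 equiv), Cp2ZrCl2 (0.25 equiv), ClCH2CH2Cl, 0 °C → rt; volatiles and excess Me3Al removed in vacuo; THF; then 8, Pd(PPh3)4 (5 mol%), rt
Reagents that add atoms: none
Why: Zirconium-catalysed methylalumination (Negishi carboalumination) of the terminal alkyne adds methyl and metal syn across the triple bond with methyl on the internal carbon, and transfer to aluminium gives the (E)-alkenyldimethylalane 13, which creates the C3''–CH3 bond. The trisubstituted alkene of 11 should not be carbometalated, because the reagent needs the unhindered triple bond. After free Me3Al is stripped off and the residue is taken up in THF, zerovalent palladium inserts into the benzylic C–Cl bond of 8, the alkenyl group passes from aluminium to palladium in preference to methyl, and reductive elimination forms C1''–C2'' with retention of alkene geometry. The closest known reaction type is the palladium-catalysed coupling of carboalumination-derived alkenylalanes with benzylic halides to give allylated arenes. No ring is closed and no stereocentre is formed; the stereochemical element is the E geometry of C2''=C3'', which follows from syn addition with aluminium on the terminal carbon and from stereoretentive coupling. The step needs chemoselectivity towards two acetals: the aldehyde is masked as the dioxolane so that the alane cannot add to it, and THF coordination together with removal of Me3Al tempers the Lewis acidity that could open the dioxolane or the MOM ether. The benzylpalladium intermediate has no β-hydrogen, so elimination pathways are closed, and bond formation at the benzylic carbon excludes allylic transposition.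

Step 7
Reactants: 14 2-{2-[(2E)-3,7-dimethylocta-2,6-dien-1-yl]-4-methoxy-3-(methoxymethoxy)phenyl}-1,3-dioxolane
Product: 15 2-[(2E)-3,7-dimethylocta-2,6-dien-1-yl]-4-methoxy-3-(methoxymethoxy)benzaldehyde
Conditions: 1 M aq. HCl, THF, 0 °C → rt
Reagents that add atoms: water, O
Why: Acid-catalysed acetal hydrolysis; the benzaldehyde acetal ionises far more readily (cation stabilised by the para methoxy group) than the aryl MOM ether, so the aldehyde should be released selectively, and cold dilute acid should not protonate the trisubstituted alkenes.

Step 8
Reactants: 16 1-(2,6-dihydroxy-4-methoxyphenyl)ethan-1-one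
Product: 17 1-[2-hydroxy-4-methoxy-6-(methoxymethoxy)phenyl]ethan-1-one
Conditions: MOMCl (1.1 equiv), i-Pr2NEt, CH2Cl2, 0 °C → rt
Reagents that add atoms: chloromethyl methyl ether (MOMCl), COCCl
Why: Mono-etherification of a symmetric diol-type substrate: either hydroxyl gives 17, and the remaining hydroxyl is held in a hydrogen bond to the ketone and should be too poor a nucleophile to react a second time under these conditions.

Step 9
Reactants: 15 2-[(2E)-3,7-dimethylocta-2,6-dien-1-yl]-4-methoxy-3-(methoxymethoxy)benzaldehyde; 17 1-[2-hydroxy-4-methoxy-6-(methoxymethoxy)phenyl]ethan-1-one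
Product: 18 (2E)-3-{2-[(2E)-3,7-dimethylocta-2,6-dien-1-yl]-4-methoxy-3-(methoxymethoxy)phenyl}-1-[2-hydroxy-4-methoxy-6-(methoxymethoxy)phenyl]prop-2-en-1-one
Conditions: KOH, EtOH/H2O, rt
Reagents that add atoms: none
Why: Claisen–Schmidt condensation: the enolate of 17 adds to the non-enolisable aldehyde 15 and the aldol dehydrates by E1cB to the E enone; in strong base the product rests as the phenoxide of the open chalcone, so ring closure is left to the next step.

Step 10
Reactants: 18 (2E)-3-{2-[(2E)-3,7-dimethylocta-2,6-dien-1-yl]-4-methoxy-3-(methoxymethoxy)phenyl}-1-[2-hydroxy-4-methoxy-6-(methoxymethoxy)phenyl]prop-2-en-1-one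
Product: 19 (2S)-2-{2-[(2E)-3,7-dimethylocta-2,6-dien-1-yl]-4-methoxy-3-(methoxymethoxy)phenyl}-7-methoxy-5-(methoxymethoxy)-2,3-dihydro-4H-chromen-4-one
Conditions: thiourea from 9-amino-9-deoxy-epi-quinidine and 3,5-bis(trifluoromethyl)phenyl isothiocyanate (10 mol%), toluene, rt
Reagents that add atoms: none
Why: Catalytic enantioselective intramolecular oxa-Michael addition (6-endo-trig) of a 2'-hydroxychalcone: the quinuclidine nitrogen activates the phenol as a general base while the thiourea hydrogen-bonds to the enone carbonyl, so the oxygen is delivered to one enantiotopic face of the β-carbon and C2 is set as S by the catalyst alone; the 6'-oxygen substituent should bias the equilibrium towards the closed flavanone.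

Step 11
Reactants: 19 (2S)-2-{2-[(2E)-3,7-dimethylocta-2,6-dien-1-yl]-4-methoxy-3-(methoxymethoxy)phenyl}-7-methoxy-5-(methoxymethoxy)-2,3-dihydro-4H-chromen-4-one
Product: 20 (2S)-2-{2-[(2E)-3,7-dimethylocta-2,6-dien-1-yl]-3-hydroxy-4-methoxyphenyl}-5-hydroxy-7-methoxy-2,3-dihydro-4H-chromen-4-one
Conditions: HCl (1.25 M in MeOH), 0 °C → rt
Reagents that add atoms: none
Why: Acid-catalysed acetal exchange transfers both methoxymethyl groups to methanol; the C5 ether, activated by the peri carbonyl, should go first, and mild anhydrous acid at low temperature is chosen to spare the diene and the C2 stereocentre.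

## Compound list

1 | isovanillin (3-hydroxy-4-methoxybenzaldehyde) | COc1ccc(C=O)cc1O | starting material
2 | 4-methoxy-3-(methoxymethoxy)benzaldehyde | COCOc1cc(C=O)ccc1OC | intermediate
3 | 2-[4-methoxy-3-(methoxymethoxy)phenyl]-1,3-dioxolane | COCOc1cc(C2OCCO2)ccc1OC | intermediate
4 | [6-(1,3-dioxolan-2-yl)-3-methoxy-2-(methoxymethoxy)phenyl]lithium | [Li]c1c(C2OCCO2)ccc(OC)c1OCOC | intermediate
5 | 6-(1,3-dioxolan-2-yl)-3-methoxy-2-(methoxymethoxy)benzaldehyde | O=Cc1c(C2OCCO2)ccc(OC)c1OCOC | intermediate
6 | [6-(1,3-dioxolan-2-yl)-3-methoxy-2-(methoxymethoxy)phenyl]methanol | OCc1c(C2OCCO2)ccc(OC)c1OCOC | intermediate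
7 | [6-(1,3-dioxolan-2-yl)-3-methoxy-2-(methoxymethoxy)phenyl]methyl methanesulfonate | CS(=O)(=O)OCc1c(C2OCCO2)ccc(OC)c1OCOC | intermediate
8 | 2-[2-(chloromethyl)-4-methoxy-3-(methoxymethoxy)phenyl]-1,3-dioxolane | ClCc1c(C2OCCO2)ccc(OC)c1OCOC | intermediate
9 | 6-methylhept-5-en-2-one | CC(=O)CCC=C(C)C | starting material
10 | diethyl 6-methylhepta-1,5-dien-2-yl phosphate | C=C(CCC=C(C)C)OP(=O)(OCC)OCC | intermediate
11 | 6-methylhept-5-en-1-yne | C#CCCC=C(C)C | intermediate
12 | trimethylaluminium | C[Al](C)C | starting material
13 | [(1E)-2,6-dimethylhepta-1,5-dien-1-yl]dimethylalumane | C[Al](C)/C=C(\C)CCC=C(C)C | intermediate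
14 | 2-{2-[(2E)-3,7-dimethylocta-2,6-dien-1-yl]-4-methoxy-3-(methoxymethoxy)phenyl}-1,3-dioxolane | COCOc1c(OC)ccc(C2OCCO2)c1C/C=C(\C)CCC=C(C)C | intermediate
15 | 2-[(2E)-3,7-dimethylocta-2,6-dien-1-yl]-4-methoxy-3-(methoxymethoxy)benzaldehyde | COCOc1c(OC)ccc(C=O)c1C/C=C(\C)CCC=C(C)C | intermediate
16 | 1-(2,6-dihydroxy-4-methoxyphenyl)ethan-1-one | CC(=O)c1c(O)cc(OC)cc1O | starting material
17 | 1-[2-hydroxy-4-methoxy-6-(methoxymethoxy)phenyl]ethan-1-one | CC(=O)c1c(O)cc(OC)cc1OCOC | intermediate
18 | (2E)-3-{2-[(2E)-3,7-dimethylocta-2,6-dien-1-yl]-4-methoxy-3-(methoxymethoxy)phenyl}-1-[2-hydroxy-4-methoxy-6-(methoxymethoxy)phenyl]prop-2-en-1-one | COCOc1cc(OC)cc(O)c1C(=O)/C=C/c1ccc(OC)c(OCOC)c1C/C=C(\C)CCC=C(C)C | intermediate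
19 | (2S)-2-{2-[(2E)-3,7-dimethylocta-2,6-dien-1-yl]-4-methoxy-3-(methoxymethoxy)phenyl}-7-methoxy-5-(methoxymethoxy)-2,3-dihydro-4H-chromen-4-one | COc1cc(OCOC)c2c(c1)O[C@H](c1ccc(OC)c(OCOC)c1C/C=C(\C)CCC=C(C)C)CC2=O | intermediate
20 | (2S)-2-{2-[(2E)-3,7-dimethylocta-2,6-dien-1-yl]-3-hydroxy-4-methoxyphenyl}-5-hydroxy-7-methoxy-2,3-dihydro-4H-chromen-4-one | COc1cc(O)c2c(c1)O[C@H](c1ccc(OC)c(O)c1C/C=C(\C)CCC=C(C)C)CC2=O | target

## Step count and least certain steps

Total: 11 steps. Longest linear sequence: 9 steps from 1 (steps 1, 2, 3, 4, 6, 7, 9, 10, 11). Steps 5 and 8 are one-step side branches.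

**Step 6 (key step).**
- Risk: residual organoaluminium may open the dioxolane or the MOM ether by Lewis acid activation, or transfer methyl instead of alkenyl to the benzylpalladium species. Oxidative addition and transmetalation at the doubly ortho-substituted benzylic carbon may also be slow enough for homocoupling of the chloride to compete.
- Fallback: it sets out from 13 (made as in step 6) and from 8, and returns at 14. Iodinolysis of 13 (I2, THF, −30 → 0 °C) should give (1E)-1-iodo-2,6-dimethylhepta-1,5-diene F1, which can be purified. Insertion of Zn dust into 8 in the presence of LiCl in THF should give {[6-(1,3-dioxolan-2-yl)-3-methoxy-2-(methoxymethoxy)phenyl]methyl}zinc chloride F2. Negishi coupling of F2 with F1 under Pd(PPh3)4 in THF should then give 14. The same two bonds are formed, but the polarity is reversed and aluminium never meets the acetals.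

**Step 10.**
- Risk: facial selectivity in the ring closure may be poor with the ortho-substituted ring B, and enantiopurity may erode through reversible ring opening under the amine catalyst.
- Fallback: it sets out from 18 and returns at 19. Ring closure without stereocontrol (NaOAc, EtOH, reflux) should give racemic 2-{2-[(2E)-3,7-dimethylocta-2,6-dien-1-yl]-4-methoxy-3-(methoxymethoxy)phenyl}-7-methoxy-5-(methoxymethoxy)-2,3-dihydro-4H-chromen-4-one F3. Kinetic resolution by asymmetric transfer hydrogenation with RhCl(Cp*)[(R,R)-TsDPEN], HCO2H/Et3N in EtOAc at rt is expected to reduce the 2R enantiomer to the cis alcohol (2R,4R)-2-{2-[(2E)-3,7-dimethylocta-2,6-dien-1-yl]-4-methoxy-3-(methoxymethoxy)phenyl}-7-methoxy-5-(methoxymethoxy)-3,4-dihydro-2H-chromen-4-ol F4 and to leave 19, which is separated by chromatography. Half of the material is sacrificed; the isolated alkenes are not reduced by this catalyst.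

**Step 11.**
- Risk: the freed C3' hydroxyl may add to C3'' under acid (chroman formation), methanol may add to the alkenes, and optical purity may be lost by acid-mediated ring opening during the longer exposure that the unactivated ring B ether needs.
- Fallback: it sets out from 14 and returns at 20, and it moves the harder deprotection to a stage with no stereocentre. Treatment of 14 with 2 M aq. HCl in THF at 40 °C should remove the acetal and the MOM ether together to give 2-[(2E)-3,7-dimethylocta-2,6-dien-1-yl]-3-hydroxy-4-methoxybenzaldehyde F5. Claisen–Schmidt condensation of F5 with 17 (excess KOH, EtOH/H2O) should give (2E)-3-{2-[(2E)-3,7-dimethylocta-2,6-dien-1-yl]-3-hydroxy-4-methoxyphenyl}-1-[2-hydroxy-4-methoxy-6-(methoxymethoxy)phenyl]prop-2-en-1-one F6. The thiourea-catalysed closure of step 10 should give (2S)-2-{2-[(2E)-3,7-dimethylocta-2,6-dien-1-yl]-3-hydroxy-4-methoxyphenyl}-7-methoxy-5-(methoxymethoxy)-2,3-dihydro-4H-chromen-4-one F7. Only the carbonyl-activated C5 ether then remains, and brief exposure to dilute HCl in MeOH at 0 °C should give 20. The phenol–alkene cyclisation risk is thereby tested early on an achiral intermediate.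

**Step 3.**
- Risk: deprotonation may compete at C5, C6 or the acetal methine, giving regioisomers or acetal fragmentation.
- Fallback: it sets out from 1 and returns at 4, replacing deprotonation by halogen–metal exchange. Bromination of 1 (Br2, NaOAc, AcOH), which goes ortho to the hydroxyl, should give 2-bromo-3-hydroxy-4-methoxybenzaldehyde F8. MOM protection as in step 1 should give 2-bromo-4-methoxy-3-(methoxymethoxy)benzaldehyde F9, and acetalisation as in step 2 should give 2-[2-bromo-4-methoxy-3-(methoxymethoxy)phenyl]-1,3-dioxolane F10. Bromine–lithium exchange (n-BuLi, THF, −78 °C) generates 4 at a defined position, and the DMF and NaBH4 treatment of step 3 follows.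

## Further compounds

F1 | step 6 | (1E)-1-iodo-2,6-dimethylhepta-1,5-diene | I/C=C(\C)CCC=C(C)C
F2 | step 6 | {[6-(1,3-dioxolan-2-yl)-3-methoxy-2-(methoxymethoxy)phenyl]methyl}zinc chloride | Cl[Zn]Cc1c(C2OCCO2)ccc(OC)c1OCOC
F3 | step 10 | racemic 2-{2-[(2E)-3,7-dimethylocta-2,6-dien-1-yl]-4-methoxy-3-(methoxymethoxy)phenyl}-7-methoxy-5-(methoxymethoxy)-2,3-dihydro-4H-chromen-4-one | COc1cc(OCOC)c2c(c1)OC(c1ccc(OC)c(OCOC)c1C/C=C(\C)CCC=C(C)C)CC2=O
F4 | step 10 | (2R,4R)-2-{2-[(2E)-3,7-dimethylocta-2,6-dien-1-yl]-4-methoxy-3-(methoxymethoxy)phenyl}-7-methoxy-5-(methoxymethoxy)-3,4-dihydro-2H-chromen-4-ol | COc1cc(OCOC)c2c(c1)O[C@@H](c1ccc(OC)c(OCOC)c1C/C=C(\C)CCC=C(C)C)C[C@H]2O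
F5 | step 11 | 2-[(2E)-3,7-dimethylocta-2,6-dien-1-yl]-3-hydroxy-4-methoxybenzaldehyde | COc1ccc(C=O)c(C/C=C(\C)CCC=C(C)C)c1O
F6 | step 11 | (2E)-3-{2-[(2E)-3,7-dimethylocta-2,6-dien-1-yl]-3-hydroxy-4-methoxyphenyl}-1-[2-hydroxy-4-methoxy-6-(methoxymethoxy)phenyl]prop-2-en-1-one | COCOc1cc(OC)cc(O)c1C(=O)/C=C/c1ccc(OC)c(O)c1C/C=C(\C)CCC=C(C)C
F7 | step 11 | (2S)-2-{2-[(2E)-3,7-dimethylocta-2,6-dien-1-yl]-3-hydroxy-4-methoxyphenyl}-7-methoxy-5-(methoxymethoxy)-2,3-dihydro-4H-chromen-4-one | COc1cc(OCOC)c2c(c1)O[C@H](c1ccc(OC)c(O)c1C/C=C(\C)CCC=C(C)C)CC2=O
F8 | step 3 | 2-bromo-3-hydroxy-4-methoxybenzaldehyde | COc1ccc(C=O)c(Br)c1O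
F9 | step 3 | 2-bromo-4-methoxy-3-(methoxymethoxy)benzaldehyde | COCOc1c(Br)c(C=O)ccc1OC
F10 | step 3 | 2-[2-bromo-4-methoxy-3-(methoxymethoxy)phenyl]-1,3-dioxolane | COCOc1c(Br)c(C2OCCO2)ccc1OC
A1 | alternative 1 | 3-methoxyfuran | COc1ccoc1
A2 | alternative 1 | methyl (5E)-6,10-dimethylundeca-5,9-dien-2-ynoate | COC(=O)C#CC/C=C(\C)CCC=C(C)C
A3 | alternative 1 | methyl 2-[(2E)-3,7-dimethylocta-2,6-dien-1-yl]-3-hydroxy-4-methoxybenzoate | COC(=O)c1ccc(OC)c(O)c1C/C=C(\C)CCC=C(C)C
A4 | alternative 2 | (2S)-6-(diazoacetyl)-2-{2-[(2E)-3,7-dimethylocta-2,6-dien-1-yl]-4-methoxy-3-(methoxymethoxy)phenyl}-2,3-dihydro-4H-pyran-4-one | [N-]=[N+]=CC(=O)C1=CC(=O)C[C@@H](c2ccc(OC)c(OCOC)c2C/C=C(\C)CCC=C(C)C)O1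
A5 | alternative 2 | methoxyacetylene | COC#C
A6 | alternative 2 | (2S)-2-{2-[(2E)-3,7-dimethylocta-2,6-dien-1-yl]-4-methoxy-3-(methoxymethoxy)phenyl}-5-hydroxy-7-methoxy-2,3-dihydro-4H-chromen-4-one | COc1cc(O)c2c(c1)O[C@H](c1ccc(OC)c(OCOC)c1C/C=C(\C)CCC=C(C)C)CC2=O
A7 | alternative 3 | methyl (3S)-3-{2-[(2E)-3,7-dimethylocta-2,6-dien-1-yl]-4-methoxy-3-(methoxymethoxy)phenyl}-3-hydroxypropanoate | COC(=O)C[C@H](O)c1ccc(OC)c(OCOC)c1C/C=C(\C)CCC=C(C)C
A8 | alternative 3 | 3,5-dimethoxy-2-(trimethylsilyl)phenyl trifluoromethanesulfonate | COc1cc(OC)c([Si](C)(C)C)c(OS(=O)(=O)C(F)(F)F)c1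
A9 | alternative 3 | (2S)-2-{2-[(2E)-3,7-dimethylocta-2,6-dien-1-yl]-4-methoxy-3-(methoxymethoxy)phenyl}-5,7-dimethoxy-2,3-dihydro-4H-chromen-4-one | COc1cc(OC)c2c(c1)O[C@H](c1ccc(OC)c(OCOC)c1C/C=C(\C)CCC=C(C)C)CC2=O
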